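**Retrosynthetic overview**
1. No ring is formed: the benzene ring is bought as 2,4-dimethoxyphenol (1), whose only free position ortho to OH becomes C6.
2. Key disconnection (last bond made): ArCH2–CH2R, between the benzylic carbon of Mannich base 2 (latent electrophile) and the former carbonyl carbon of a C20 aldehyde.
3. The C20 partner is 1-eicosanol (3), oxidised to eicosanal (4). Its N–H hydrazone 5 acts as a traceless alkyl-carbanion equivalent, so two carbons that are both electrophilic in their normal form are joined.
4. In the key step 2 releases o-quinone methide 6, 5 adds 1,4, and the alkyl diazene 7 loses N2 to give target 8 directly, with no functional group left to remove.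
5. Carbon count: chain C1 comes from formaldehyde (Mannich step), C2–C21 from 4.

Assumption: the target has no stereocentre and no stereogenic double bond, so "single enantiomer" needs no stereocontrol; the SMILES is taken as written.

**Step 1**
Reactants: 1 2,4-dimethoxyphenol
Product: 2 2-[(dimethylamino)methyl]-4,6-dimethoxyphenol
Conditions: 37% aq. CH2O (1.2 equiv), 40% aq. Me2NH (1.5 equiv), EtOH, N2, rt → reflux, 12 h
Reagents that add atoms: formaldehyde, C=O; dimethylamine, CNC
Why: Phenol Mannich reaction (ortho-aminomethylation): the iminium attacks the only free position ortho to OH (para is blocked by OMe, and the positions meta to OH are not activated under neutral Mannich conditions), so one regioisomer is expected.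

**Step 2**
Reactants: 3 1-eicosanol
Product: 4 eicosanal
Conditions: TEMPO (10 mol %), PhI(OAc)2 (1.1 equiv), CH2Cl2, rt
Reagents that add atoms: none
Why: TEMPO/PhI(OAc)2 (oxoammonium) oxidation of a primary alcohol stops at the aldehyde under anhydrous conditions, and no other functional group is present.

**Step 3**
Reactants: 2 2-[(dimethylamino)methyl]-4,6-dimethoxyphenol; 4 eicosanal
Product: 8 6-n-heneicosyl-2,4-dimethoxyphenol (target), via eicosanal hydrazone 5 (not isolated), via o-quinone methide 6 (not isolated), via alkyl diazene 7 (not isolated)
Conditions: 4 (1.5 equiv), N2H4·H2O, THF, rt, 1 h; then 2, [Ru(p-cymene)Cl2]2 (2.5 mol %), dmpe (5 mol %), K3PO4 (0.5 equiv), CsF, 1,4-dioxane, 100 °C, N2 sweep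
Reagents that add atoms: hydrazine (used as the hydrate), NN (supplies the two N atoms of 5 and 7, which leave as N2; none remains in 8)
Why: Proposed new method: on heating, Mannich base 2 expels Me2NH (retro-Mannich through its phenoxide/ammonium zwitterion) to give the electron-rich o-quinone methide 6, while Ru(II)/dmpe/K3PO4 converts the N–H hydrazone 5 into a metal-bound aza-allyl species whose carbon (the former C=O carbon) adds 1,4 to the exocyclic CH2 of 6 with re-aromatisation to give diazene 7, which loses N2 under base (Wolff–Kishner-type) and leaves a plain CH2; N-attack of 5, Me2NH or hydrazine on 6 is reversible whereas C–C formation followed by N2 loss is not, which should funnel material to 8; the closest known reaction types are the Ru-catalysed conjugate addition of N-unsubstituted aldehyde hydrazones (aldehydes as alkyl-carbanion equivalents) to electron-poor alkenes and the trapping by soft nucleophiles of o-quinone methides released thermally from phenolic Mannich bases; the one stereocentre of 7 is racemic and is erased on N2 loss.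

**Compound list**
1 | 2,4-dimethoxyphenol | COc1ccc(O)c(OC)c1 | starting material
2 | 2-[(dimethylamino)methyl]-4,6-dimethoxyphenol | CN(C)Cc1cc(OC)cc(OC)c1O | intermediate
3 | 1-eicosanol (icosan-1-ol) | CCCCCCCCCCCCCCCCCCCCO | starting material
4 | eicosanal (icosanal) | CCCCCCCCCCCCCCCCCCCC=O | intermediate
5 | (E)-eicosanal hydrazone (formed in the flask, not isolated) | CCCCCCCCCCCCCCCCCCC/C=N/N | intermediate
6 | 2,4-dimethoxy-6-methylidenecyclohexa-2,4-dien-1-one (o-quinone methide, not isolated) | C=C1C=C(OC)C=C(OC)C1=O | intermediate
7 | [1-(2-hydroxy-3,5-dimethoxyphenyl)henicosan-2-yl]diazene (racemic at C2, not isolated) | CCCCCCCCCCCCCCCCCCCC(N=N)Cc1cc(OC)cc(OC)c1O | intermediate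
8 | 6-n-heneicosyl-2,4-dimethoxyphenol (achiral) | CCCCCCCCCCCCCCCCCCCCCc1cc(OC)cc(OC)c1O | target

**Total step count:** 3
**Longest linear sequence:** 2 steps (1 → 2 → 8, or 3 → 4 → 8)

**Steps most likely to fail, with fallbacks**

Step 3 is the most at risk. The hydrazone may attack 6 only through nitrogen, 6 may oligomerise, or the ene-hydrazine tautomer of 5 may react through its α-carbon. The fallback sets out from 2 and 4 and keeps the same bond but uses a true acyl anion. A thiazolium-derived N-heterocyclic carbene (3-benzyl-5-(2-hydroxyethyl)-4-methylthiazolium chloride 20 mol %, Cs2CO3, 1,4-dioxane, 90 °C) turns 4 into a catalyst-bound acyl anion equivalent. This adds to 6 as it is released from 2 (Stetter-type acylation of an o-quinone methide) and gives 1-(2-hydroxy-3,5-dimethoxyphenyl)henicosan-2-one F1. The ketone is kept away from acid, which would close it to a benzofuran. Condensation with N2H4·H2O gives 1-(2-hydroxy-3,5-dimethoxyphenyl)henicosan-2-one hydrazone F2. KOtBu in DMSO (Wolff–Kishner reduction, Cram modification) then expels N2, and the fallback comes back to the route at 8.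

Step 1 is second. The Mannich reaction of this electron-rich, air-sensitive phenol may be sluggish or give some attack at C5. The fallback sets out from 1. Magnesium-mediated ortho-formylation (MgCl2, Et3N, paraformaldehyde, MeCN, reflux) is directed strictly ortho to OH through the magnesium phenoxide and gives 2-hydroxy-3,5-dimethoxybenzaldehyde F3. Reductive amination with Me2NH and NaBH(OAc)3 in 1,2-dichloroethane then comes back to the route at 2.

Step 2 is third. The long-chain alcohol is poorly soluble, and alcohol plus aldehyde can form a hemiacetal that is oxidised to eicosyl eicosanoate. The fallback sets out from 3 and avoids having alcohol and aldehyde together. Heating 3 with 48% HBr and catalytic H2SO4 gives 1-bromoeicosane F4. Ganem oxidation with anhydrous trimethylamine N-oxide in DMSO at rt (O-alkylation, then elimination) comes back to the route at 4.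

**Further compounds**
F1 | step 3 | 1-(2-hydroxy-3,5-dimethoxyphenyl)henicosan-2-one | CCCCCCCCCCCCCCCCCCCC(=O)Cc1cc(OC)cc(OC)c1O
F2 | step 3 | 1-(2-hydroxy-3,5-dimethoxyphenyl)henicosan-2-one hydrazone (E/Z mixture) | CCCCCCCCCCCCCCCCCCCC(=NN)Cc1cc(OC)cc(OC)c1O
F3 | step 1 | 2-hydroxy-3,5-dimethoxybenzaldehyde | O=Cc1cc(OC)cc(OC)c1O
F4 | step 2 | 1-bromoeicosane | CCCCCCCCCCCCCCCCCCCCBr
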